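**Remark (assumption):** the SMILES contains no stereocentre and the molecule is achiral (two identical rings on one CH2), so the "single enantiomer" requirement is met by constitution alone and no step has to set or preserve a stereocentre. Ring positions of the target are numbered C1 (butanoyl), C2 (OH), C3 (CH2 bridge), C4 (OH), C5 (CH3), C6 (OCH3).

## Structural features

Pseudoaspidin is a methylene-bis(acylphloroglucinol): two identical hexasubstituted benzene rings joined by a single CH2, with no stereocentre and no other ring. Going round each ring, C1 carries the butanoyl group, C2 an OH, C3 the CH2 bridge, C4 an OH, C5 a CH3 and C6 an OCH3. The bridge carbon therefore lies between the two free phenols and para to the methoxy group, and the methoxy group is wedged between the C-methyl and the acyl group. The three oxygens of each ring are all different (chelated OH at C2, free OH at C4, OMe at C6), and the acyl group sits ortho to the OMe, not between two hydroxyls as in the isomeric aspidinol pattern. Fragile points are the electron-rich polyphenol rings (air oxidation), the diarylmethane link (ipso-protonation in strong acid, retro-Michael loss of an o-quinone methide in base) and the O-methyl group next to the ketone (chelation-assisted cleavage by hard Lewis acids). The real difficulty is regiochemical, not skeletal: each ring derives from a methylphloroglucinol monomethyl ether nucleus with two nucleophilic ring carbons, C1 and C3, each activated by three oxygens, and one must take the acyl group and the other the bridge, on both rings. The key step exploits the C2 symmetry about the CH2 together with this two-site pattern: once C3 of both rings is tied up in the bridge, C1–H is the only ring C–H left on each ring, so both acyl groups can be introduced last, in one two-directional acylation, with no choice of site left. In one sentence, the route is a double Friedel–Crafts butanoylation of the preformed, acyl-free tetraphenolic diarylmethane, not a methylene coupling of two finished acyl monomers.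

## Logic of the disconnections

**12 ⇒ 10 + 2 × 11 (key).** The two aryl C1–C(=O) bonds are cut, one on each ring, in the same operation. The cut is made here because in 10 every ring has exactly one C–H, and it is the carbon that must carry the acyl group; the carbon at which acylation would otherwise compete is the bridgehead. The gain is two hexasubstituted acyl rings reduced to a symmetric, carbonyl-free tetraphenol, with all regiochemistry transferred to the earlier placement of the bridge. The demand on the forward step is that C-acylation outruns acid-induced cleavage or migration of the bridge and spares the O-methyl groups.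

**10 ⇒ 8 (through 9).** No C–C bond is cut: the bridge C–H is traced back to C–OH, and the four phenolic O–H bonds to O–CH2OMe. The carbinol is what a one-carbon electrophile at the ester level gives with two aryl anions, and the acetal groups are the directing groups that make those anions. The gain is that the bridge becomes the product of a carbonyl addition. The demand is that reduction of the carbinol precedes unmasking of the phenols, and that the acetal-derived electrophile is destroyed before it can alkylate the freed rings.

**8 ⇒ 2 × 4 + 5 (through 6 and 7).** Both aryl–CH(OH) bonds are cut. On each ring the bridge carbon sits between the two masked hydroxyls, which is exactly the site that directed ortho-metalation selects. The bridge is thus placed by coordination, not by innate nucleophilicity, under which both free ring carbons would compete and oligomerise. The gain is a 21-carbon symmetric core reduced to one pentasubstituted arene and a C1 unit. The demand is lithiation at C4 rather than C6 of 4, and a double addition despite four ortho substituents.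

**4 ⇒ 3.** The three C–H bonds of the ring methyl are traced back to a formyl C=O. The formyl group is kept until here because it is the element that differentiates the ring oxygens in the preceding steps; it then becomes the C-methyl group. The demand is a deoxygenation under basic conditions that leave the acetals intact.

**3 ⇒ 2 ⇒ 1.** The O–CH3 bond and then the two O–CH2OMe bonds are cut. In 1 the hydroxyls differ only by chelation to the formyl group, so the two unchelated ones are masked first and the chelated one is methylated afterwards. This puts the single O-methyl group next to the future C-methyl group. The gain is arrival at a commercial, symmetric trihydroxy aldehyde. The demand is that the bis-alkylation stops before the chelated hydroxyl reacts.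

## Other disconnections considered

**Alternative 1:** (the first idea) Both aryl–CH2 bonds of 12 are cut last. Forward: 5-methoxy-4-methylbenzene-1,3-diol A1 is acylated with 11 to the monomer 1-(4,6-dihydroxy-2-methoxy-3-methylphenyl)butan-1-one A2, and two molecules of A2 are joined with formaldehyde. The bridging itself is sound, since A2 has a single free ring carbon and a deactivated ring. The weakness is the acylation of A1: it has two competing carbons, each activated by three oxygens, and attack between the two hydroxyls gives the aspidinol-type isomer 1-(2,6-dihydroxy-4-methoxy-3-methylphenyl)butan-1-one A3. Nothing in A1 biases the reaction towards A2, so the route is shorter on paper but leaves its regiochemistry to chance. The chosen plan removes the competing site by placing the bridge there first.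

**Alternative 2:** One aryl–CH2 bond is cut as a C–H/C–H union of like polarity. Forward: the C3-methyl of 1-(2,4-dihydroxy-6-methoxy-3,5-dimethylphenyl)butan-1-one A4 is oxidised (DDQ, Ag2O or an anode) to the o-quinone methide 4-butanoyl-5-hydroxy-3-methoxy-2-methyl-6-methylidenecyclohexa-2,4-dien-1-one A5, which is trapped by A2. Three structural grounds speak against it. A4 has two ortho-methyl groups that can both form a quinone methide through the C4 hydroxyl. The doubly benzylic CH2 of the product should be oxidised more easily than the methyl group of A4, so over-oxidation is expected. A2 is itself an oxidisable polyphenol and must still be made, so the regiochemical problem of Alternative 1 remains.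

**Alternative 3:** In each ring the C1–C2 bond is cut, so that both benzene rings are built at once. Forward: 3,3'-methylenebis[4-hydroxy-5-methyl-6-(2-oxopentyl)-2H-pyran-2-one] A6 undergoes a double base-mediated ring-opening and Claisen recyclisation to 1,1'-[methylenebis(2,4,6-trihydroxy-5-methylbenzene-3,1-diyl)]di(butan-1-one) A7, followed by double O-methylation. This is two-directional and the bridge comes from a clean condensation, but it ends at A7 with three free hydroxyls per ring. The methylation needed is at the hydroxyl flanked by C-methyl and acyl, which is chelated and the most hindered, while the unchelated hydroxyl is the most acidic. No handle for that selectivity is visible, and the route to A6 is longer than the chosen one.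

Key step: step 6

## Route

Step 1
Reactants: 1 2,4,6-trihydroxybenzaldehyde
Product: 2 2-hydroxy-4,6-bis(methoxymethoxy)benzaldehyde
Conditions: MOMCl (2.2 equiv), i-Pr2NEt (3 equiv), CH2Cl2/DMF, 0 °C → rt
Reagents that add atoms: chloromethyl methyl ether, COCCl
Why: Base-mediated O-alkylation (MOM ether formation); the para-OH and one of the two equivalent ortho-OH groups react, while the remaining ortho-OH is held in a hydrogen bond to the formyl oxygen and is much less nucleophilic, so the reaction should stop at the single possible bis-ether.

Step 2
Reactants: 2 2-hydroxy-4,6-bis(methoxymethoxy)benzaldehyde
Product: 3 2-methoxy-4,6-bis(methoxymethoxy)benzaldehyde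
Conditions: MeI, K2CO3, DMF, 40 °C
Reagents that add atoms: iodomethane, CI
Why: Williamson O-methylation of the chelated phenol under carbonate/DMF conditions; this fixes the only O-methyl group of each future ring on the oxygen next to the formyl carbon, i.e. next to the future C-methyl group.

Step 3
Reactants: 3 2-methoxy-4,6-bis(methoxymethoxy)benzaldehyde
Product: 4 1-methoxy-3,5-bis(methoxymethoxy)-2-methylbenzene
Conditions: N2H4·H2O, KOH, diethylene glycol, 130 °C then 200 °C
Reagents that add atoms: none
Why: Wolff–Kishner reduction (hydrazone formation, then base-induced loss of N2) converts the non-enolisable, electron-rich aryl aldehyde into the aryl methyl group; the MOM acetals and the aryl methyl ether are stable to hot alkali.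

Step 4
Reactants: 4 1-methoxy-3,5-bis(methoxymethoxy)-2-methylbenzene (2 equiv); 5 ethyl formate (1 equiv)
Product: 8 bis[4-methoxy-2,6-bis(methoxymethoxy)-3-methylphenyl]methanol, via aryllithium 6 (not isolated), via benzaldehyde 7 (not isolated)
Conditions: n-BuLi (1.05 equiv per 4), THF, 0 °C, 1 h; then HCO2Et (0.5 equiv), −78 °C → rt; H2O
Reagents that add atoms: n-butyllithium, [Li]CCCC (supplies the lithium of 6 only)
Why: Directed ortho-metalation: C4–H of 4 lies between two chelating OMOM groups and should be removed in preference to C6–H, which has one OMOM and the weaker OMe director whose methyl is pushed towards C6 by the adjacent C-methyl. Two equivalents of 6 then add to the formate (acyl substitution to 7, then 1,2-addition), the standard route from aryllithiums to symmetrical diarylmethanols; the carbinol carbon bears two identical aryl groups and is not a stereocentre.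

Step 5
Reactants: 8 bis[4-methoxy-2,6-bis(methoxymethoxy)-3-methylphenyl]methanol
Product: 10 2,2'-methylenebis(5-methoxy-4-methylbenzene-1,3-diol), via tetra-MOM diarylmethane 9 (not isolated)
Conditions: Et3SiH (10 equiv), TFA (3 equiv), CH2Cl2, −20 °C; then TFA/CH2Cl2 (1:4), 0 °C → rt, under argon
Reagents that add atoms: none
Why: Ionic hydrogenation: under mild acid the carbinol ionises to a benzhydryl cation stabilised by six ring oxygens and takes hydride from the silane to give 9. The stronger acid of the second stage cleaves the four aryl MOM acetals (phenol is the better leaving group), and the excess silane should reduce the methoxymethyl cation to dimethyl ether before it can alkylate the freed rings.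

Step 6
Reactants: 10 2,2'-methylenebis(5-methoxy-4-methylbenzene-1,3-diol); 11 butanoyl chloride (2 equiv)
Product: 12 pseudoaspidin, 1,1'-[methylenebis(2,4-dihydroxy-6-methoxy-5-methylbenzene-3,1-diyl)]di(butan-1-one)
Conditions: PrCOCl (2.3 equiv), AlCl3 (6 equiv), PhNO2/CH2Cl2, 0 °C → rt; then ice/1 M HCl
Reagents that add atoms: none
Why: Twofold Friedel–Crafts C-acylation, the classical acylphloroglucinol synthesis applied to both rings of 10 at once. Butanoyl chloride and AlCl3 give the acylium ion, which on each ring attacks C6–H (locants of 10), the only unsubstituted ring carbon, activated by an ortho-OH, an ortho-OMe and a para-OH; loss of the proton and chelation of the new ketone to the neighbouring aluminium phenoxide complete the substitution. No ring is closed and no stereocentre is formed. Site selectivity, the weak point of a monomer route, is secured by the substrate: the carbon between the two hydroxyls, where a monomer would be acylated to the aspidinol pattern, is occupied on both rings by the bridge installed in step 4. One acyl group per ring is assured because no further C–H remains, and the CH2 insulates the rings electronically so that the second ring should react like the first. Any aryl butanoate formed on oxygen should either undergo Fries rearrangement to the same carbon or be hydrolysed on work-up. The step must avoid acid cleavage of the bridge by ipso-protonation and loss of the O-methyl group; low temperature, a preformed acylium complex and chelation of each ketone by its phenoxide and not by the methoxy oxygen argue for both.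

## Compound list

1 | 2,4,6-trihydroxybenzaldehyde | O=Cc1c(O)cc(O)cc1O | starting material
2 | 2-hydroxy-4,6-bis(methoxymethoxy)benzaldehyde | O=Cc1c(O)cc(OCOC)cc1OCOC | intermediate
3 | 2-methoxy-4,6-bis(methoxymethoxy)benzaldehyde | O=Cc1c(OC)cc(OCOC)cc1OCOC | intermediate
4 | 1-methoxy-3,5-bis(methoxymethoxy)-2-methylbenzene | Cc1c(OC)cc(OCOC)cc1OCOC | intermediate
5 | ethyl formate | CCOC=O | starting material
6 | [4-methoxy-2,6-bis(methoxymethoxy)-3-methylphenyl]lithium | [Li]c1c(OCOC)cc(OC)c(C)c1OCOC | intermediate (not isolated)
7 | 4-methoxy-2,6-bis(methoxymethoxy)-3-methylbenzaldehyde | O=Cc1c(OCOC)cc(OC)c(C)c1OCOC | intermediate (not isolated)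
8 | bis[4-methoxy-2,6-bis(methoxymethoxy)-3-methylphenyl]methanol | OC(c1c(OCOC)cc(OC)c(C)c1OCOC)c1c(OCOC)cc(OC)c(C)c1OCOC | intermediate
9 | bis[4-methoxy-2,6-bis(methoxymethoxy)-3-methylphenyl]methane | COCOc1cc(OC)c(C)c(OCOC)c1Cc1c(OCOC)cc(OC)c(C)c1OCOC | intermediate (not isolated)
10 | 2,2'-methylenebis(5-methoxy-4-methylbenzene-1,3-diol) | COc1cc(O)c(Cc2c(O)cc(OC)c(C)c2O)c(O)c1C | intermediate
11 | butanoyl chloride | CCCC(Cl)=O | starting material
12 | pseudoaspidin, 1,1'-[methylenebis(2,4-dihydroxy-6-methoxy-5-methylbenzene-3,1-diyl)]di(butan-1-one) | CCCC(=O)c1c(O)c(Cc2c(O)c(C)c(OC)c(C(=O)CCC)c2O)c(O)c(C)c1OC | target

## Step count and least certain steps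

Total step count: 6. Longest linear sequence: 6 steps (1 → 2 → 3 → 4 → 8 → 10 → 12). No stereocentre is present at any stage.

**Step 6 (key step).** The most likely failure is acid-promoted scrambling at the methylene bridge. Because 10 is an unacylated, very electron-rich diarylmethane, ipso-protonation and retro-Friedel–Crafts fragmentation, followed by recombination at another ring carbon or oligomerisation, can compete with acylation. Acylation on oxygen and chelation-assisted loss of the O-methyl group are lesser risks. The fallback avoids the free tetraphenol and the Lewis acid altogether while keeping the two-directional logic. It sets out from 8: step 5 is stopped after its first stage and 9 is isolated. NBS (2 equiv, MeCN, 0 °C) should brominate the single remaining ring C–H of each ring to give the dibromide bis[3-bromo-4-methoxy-2,6-bis(methoxymethoxy)-5-methylphenyl]methane F1. Bromine–lithium exchange (t-BuLi, THF, −78 °C), which should be faster than deprotonation of the bridge CH2, and addition to N-methoxy-N-methylbutanamide would give the protected diketone 1,1'-{methylenebis[6-methoxy-2,4-bis(methoxymethoxy)-5-methylbenzene-3,1-diyl]}di(butan-1-one) F2. HCl/MeOH then removes the four MOM groups from rings that are now fully substituted and acyl-deactivated, and the sequence comes back to the route at 12.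

**Step 5.** The most likely failure is electrophilic capture of the methoxymethyl cation by the freed, highly nucleophilic rings at their remaining C–H (unwanted extra methylene links) before the silane reduces it; partial cleavage at the bridge in trifluoroacetic acid is the second concern. The fallback separates reduction from deprotection and removes the acetals without protic acid. It sets out from 8, which is reduced as in the first stage and 9 isolated. TMSOTf/2,2'-bipyridyl (CH2Cl2, 0 °C) should convert the four aryl MOM ethers into silyl ethers, giving bis[4-methoxy-3-methyl-2,6-bis(trimethylsilyloxy)phenyl]methane F3, with the methoxymethyl group held on the bipyridine nitrogen. Neutral aqueous hydrolysis then returns to the route at 10.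

**Step 4.** Two things may go wrong: incomplete site selectivity of the lithiation (C4 against C6 of 4), which would carry an isomeric aryl group into the carbinol, and stalling of the second addition at the tetra-ortho-substituted stage. The fallback replaces the one-pot three-component union by a convergent two-stage sequence. It sets out from 4: lithiation and quenching with DMF give 7, which is isolated and freed from any regioisomer by crystallisation. A second portion of 6, transmetalated with CeCl3 to the less basic and more oxophilic organocerium reagent, is then added to pure 7, returning to the route at 8. No compound outside the list is made (F0).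

**Step 3.** Hydrazone formation or its decomposition may stall on the di-ortho-substituted, electron-rich aldehyde (azine formation), and the aryl methyl ether may be attacked by hydrazine/KOH at 200 °C. The fallback changes the deoxygenation from a hydrazone to a benzylic C–O hydrogenolysis. It sets out from 3: NaBH4 (MeOH, 0 °C) gives [2-methoxy-4,6-bis(methoxymethoxy)phenyl]methanol F4. Its electron-rich benzylic C–O bond should be cleaved by H2, Pd/C in EtOAc with a trace of Et3N, returning to the route at 4.

## Further compounds

F1 | step 6 | bis[3-bromo-4-methoxy-2,6-bis(methoxymethoxy)-5-methylphenyl]methane | COCOc1c(Br)c(OC)c(C)c(OCOC)c1Cc1c(OCOC)c(Br)c(OC)c(C)c1OCOC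
F2 | step 6 | 1,1'-{methylenebis[6-methoxy-2,4-bis(methoxymethoxy)-5-methylbenzene-3,1-diyl]}di(butan-1-one) | CCCC(=O)c1c(OCOC)c(Cc2c(OCOC)c(C)c(OC)c(C(=O)CCC)c2OCOC)c(OCOC)c(C)c1OC
F3 | step 5 | bis[4-methoxy-3-methyl-2,6-bis(trimethylsilyloxy)phenyl]methane | COc1cc(O[Si](C)(C)C)c(Cc2c(O[Si](C)(C)C)cc(OC)c(C)c2O[Si](C)(C)C)c(O[Si](C)(C)C)c1C
F0 | step 4 | none | none
F4 | step 3 | [2-methoxy-4,6-bis(methoxymethoxy)phenyl]methanol | OCc1c(OC)cc(OCOC)cc1OCOC
A1 | alternative 1 | 5-methoxy-4-methylbenzene-1,3-diol | Cc1c(O)cc(O)cc1OC
A2 | alternative 1 | 1-(4,6-dihydroxy-2-methoxy-3-methylphenyl)butan-1-one | CCCC(=O)c1c(O)cc(O)c(C)c1OC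
A3 | alternative 1 | 1-(2,6-dihydroxy-4-methoxy-3-methylphenyl)butan-1-one | CCCC(=O)c1c(O)cc(OC)c(C)c1O
A4 | alternative 2 | 1-(2,4-dihydroxy-6-methoxy-3,5-dimethylphenyl)butan-1-one | CCCC(=O)c1c(O)c(C)c(O)c(C)c1OC
A5 | alternative 2 | 4-butanoyl-5-hydroxy-3-methoxy-2-methyl-6-methylidenecyclohexa-2,4-dien-1-one | C=C1C(=O)C(C)=C(OC)C(C(=O)CCC)=C1O
A6 | alternative 3 | 3,3'-methylenebis[4-hydroxy-5-methyl-6-(2-oxopentyl)-2H-pyran-2-one] | CCCC(=O)CC1=C(C)C(O)=C(CC2=C(O)C(C)=C(CC(=O)CCC)OC2=O)C(=O)O1
A7 | alternative 3 | 1,1'-[methylenebis(2,4,6-trihydroxy-5-methylbenzene-3,1-diyl)]di(butan-1-one) | CCCC(=O)c1c(O)c(C)c(O)c(Cc2c(O)c(C)c(O)c(C(=O)CCC)c2O)c1O
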